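The runs come from a simulation on assumed constants; scatter was added.

The partner is what you count in this flask, where a single-handed free catalyst works on a racemate and each turnover takes up one partner.

all flasks: left-handed substrate 0.50 M; right-handed substrate 0.50 M

| run | partner | free catalyst | remark | time |
|---|---|---|---|---|
| theta | 0.30 M | 12 mM | run made earlier |  |
| epsilon | 0.30 M | 50 mM | run made earlier |  |
| beta | 0.60 M | 25 mM | run made earlier |  |
| flask | 0.300 M | 25 mM |  | 8.0 min |

| run | time / min | left-handed product / % | right-handed product / % | left-handed substrate / % |
|---|---|---|---|---|
| theta | 0.417 | 8.4 | 0.9 | 40.6 |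
| theta | 0.833 | 7.7 | 1.9 | 40.0 |
| theta | 2.00 | 6.7 | 3.4 | 40.9 |
| theta | 5.00 | 5.1 | 4.4 | 40.4 |
| epsilon | 0.417 | 17.2 | 1.8 | 31.4 |
| epsilon | 0.833 | 15.4 | 4.3 | 30.9 |
| epsilon | 2.00 | 12.8 | 6.7 | 31.5 |
| epsilon | 5.00 | 10.3 | 9.1 | 30.8 |
| beta | 1.33 | 19.7 | 6.8 | 23.9 |
| beta | 2.50 | 16.6 | 9.9 | 23.6 |
| beta | 4.00 | 14.5 | 11.5 | 24.0 |
| beta | 5.00 | 13.5 | 12.9 | 23.5 |

(standard deviation of a reading: 0.3 percentage points)

- excess of left-handed product over right-handed product in the product at 25 s
- excess of left-handed product over right-handed product in the product at 8.0 min
- part of the left-handed substrate and right-handed substrate charged together that has reacted at 8.0 min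

- free catalyst is single-handed; left-handed substrate and right-handed substrate are mirror images of each other, charged as a racemate, each of them at the stated concentration
- an excess is the difference of the two amounts in percent of their sum
- an excess is below zero if the other one leads

Take the main step first: left-handed substrate plus partner gives left-handed product. In the flask the partner is the limiting reagent, with less charged than left-handed substrate, so this step by itself ends at 30.0% of both substrates, or 12.0 turnovers per catalyst.

But the theta run reads 9.50% of product at 5.00 min, less than the 30.0% its charge allows. So try a second process, a loss of partner on its own in proportion to partner, while the main step goes with partner, catalyst and left-handed substrate. Let r be the fraction of left-handed substrate left and v the partner lost, as a fraction of the left-handed charge. Then −ln r divided by v gives the start odds, partner used by the main step per partner lost at full left-handed charge, and on this picture they scale with catalyst. Taking the partner as used up at the last readings, v is its charge less what the left-handed substrate took. Scaled to 25 mM, the last readings of theta, epsilon and beta give 1.09, 1.12 and 1.13, so take 1.11. Held constant, these odds give a conversion of 15.8% and leave r at 68.4%.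

Now let the odds thin with r, taken at its mean over the course: 0.937. That leaves r at 71.0%, a conversion of 14.5% in the flask, counting the left-handed substrate.

Last comes the interchange of the two products, which moves the excess and not their sum. The excess in the epsilon run reads 81.1% at 25 s and 6.19% at 5.00 min, a decay read as 0.561 min⁻¹, which carried on in that run gives 1.15% at 8.0 min. The theta run reads 80.6% at 0.417 min, so you take about these same two excesses for the flask.

The forecast says 80%, 1.2% and 14.3%, and has the stop come “evidently because the catalyst dies”, where your reckoning puts it in the partner.

The flask gives 78.5%, 1.09% and 14.7%. At 8.00 min the partner stands at 0% of its charge, with 99.5% of the free catalyst still free. With 71% of the left-handed substrate left, the odds put the partner lost at 0.154 M, and the decomposed reagent stands at 0.153 M.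

    partner + free catalyst + left-handed substrate → free catalyst + left-handed product (k = 20.1 M⁻² s⁻¹)
    partner + free catalyst + right-handed substrate → free catalyst + right-handed product (k = 0.235 M⁻² s⁻¹)
    left-handed product ⇌ right-handed product (k = 0.00470 s⁻¹)
    partner → decomposed reagent (k = 0.225 s⁻¹)
    free catalyst → spent catalyst (k = 1.12 × 10⁻⁵ s⁻¹)

With 0.010 M of free catalyst the neighbour flask has start odds of 0.445, and the same two passes give a conversion of 8.63%. The computed neighbour gives 8.75%.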